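**Retrosynthetic overview**

1. Target 33 ⇐ NaBH4 reduction of the ring F C4' ketone of the free polyphenol 32 (giving the 3',4'-trans diol) ⇐ global debenzylation of the benzylated fisetinidol-(4→6)-fustin 31.
2. Ring F ⇐ Mitsunobu closure of O1'–C2' in a 2'-hydroxyaryl α-benzyloxy-β-hydroxy ketone ⇐ ring D aryllithium (from the bromide) plus the Weinreb amide 26, whose C2'/C3' centres come from an Evans glycolate aldol.
3. Ring B–C2 bond ⇐ addition of an aryltrifluoroborate to the C2 oxocarbenium ion, trans to O3 and to the C4 aryl.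
4. Ring C ⇐ [4+2] of the ortho-quinone methide O1–C8a–C4a–C4 of ring A (C4 carrying ring D through the future C6') with the cis-enediol ether C2–C3 (2,2-dimethyl-1,3-dioxole). The strategy rests on the 3,4-cis relation between O3 and the C4 aryl in ring C.
5. Ring order: A, B, D and E are bought as arenes; ring C is formed in step 6 and ring F in step 18.

Key step: step 6

Assumption: the sense of induction of the chiral phosphoric acid in step 6 cannot be predicted with certainty; the (R)-catalyst is written, and its (S)-antipode is to be used if the first run gives the mirror-image adduct.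

Chroman numbering is used for both flavan units, with primed locants for the lower unit (rings D, E, F).

**Route**

Step 1
Reactants: 1 2,4-dihydroxybenzaldehyde
Product: 2 4-(benzyloxy)-2-hydroxybenzaldehyde
Conditions: BnBr (1.05 equiv), NaHCO3, MeCN, reflux
Reagents that add atoms: benzyl bromide, BrCc1ccccc1
Why: Williamson etherification; the 2-OH is hydrogen-bonded to the formyl group and less acidic, so the weak base should alkylate only the 4-OH.

Step 2
Reactants: 3 4,6-dibromoresorcinol
Product: 4 1,5-bis(benzyloxy)-2,4-dibromobenzene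
Conditions: BnBr (2.2 equiv), K2CO3, DMF, 60 °C
Reagents that add atoms: benzyl bromide, BrCc1ccccc1
Why: double Williamson etherification of an acidic dibromoresorcinol; the C2-symmetric product makes the two bromines equivalent for the next step.

Step 3
Reactants: 4 1,5-bis(benzyloxy)-2,4-dibromobenzene; 2 4-(benzyloxy)-2-hydroxybenzaldehyde
Product: 7 [4-(benzyloxy)-2-hydroxyphenyl][2,4-bis(benzyloxy)-5-bromophenyl]methanol (racemic), via aryllithium 5 (not isolated), via sodium phenoxide 6 (not isolated)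
Conditions: 4, n-BuLi (1.0 equiv), THF, −78 °C; separately 2, NaH (1.05 equiv), THF, 0 °C; phenoxide solution added at −78 °C, then −78 → −20 °C; aq. NH4Cl (no acid), Et3N-deactivated silica
Reagents that add atoms: none
Why: mono bromine–lithium exchange with one equivalent of n-BuLi, then 1,2-addition of the aryllithium to the aldehyde whose phenol is masked as its sodium salt (standard access to ortho-hydroxybenzhydrols); the carbinol centre is formed racemic and is erased in step 6.

Step 4
Reactants: 8 2,2-dimethyl-1,3-dioxolane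
Product: 9 4-chloro-2,2-dimethyl-1,3-dioxolane (racemic)
Conditions: SO2Cl2 (1.0 equiv), azobisisobutyronitrile (cat.), neat, 65 °C, N2 sweep; distillation
Reagents that add atoms: sulfuryl chloride, O=S(=O)(Cl)Cl
Why: radical-chain chlorination at the only oxygen-activated C–H positions (C4/C5), the same reaction type as the chlorination of ethylene carbonate; the gas sweep removes HCl from the acid-sensitive ketal.

Step 5
Reactants: 9 4-chloro-2,2-dimethyl-1,3-dioxolane
Product: 10 2,2-dimethyl-1,3-dioxole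
Conditions: KOt-Bu, tetraglyme, 0 → 50 °C, product distilled out of the mixture and stored over K2CO3
Reagents that add atoms: none
Why: base-induced dehydrochlorination (E2) of the α-chloro ether should give the cyclic cis-enediol ether, which is removed by distillation as it forms.

Step 6
Reactants: 7 [4-(benzyloxy)-2-hydroxyphenyl][2,4-bis(benzyloxy)-5-bromophenyl]methanol; 10 2,2-dimethyl-1,3-dioxole
Product: 12 (2S,3S,4R)-7-(benzyloxy)-4-[2,4-bis(benzyloxy)-5-bromophenyl]chromane-2,3-diol 2,3-O-isopropylidene acetal (H-2/H-3/H-4 all cis), via ortho-quinone methide 11 (not isolated)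
Conditions: (R)-3,3'-bis(2,4,6-triisopropylphenyl)-1,1'-binaphthyl-2,2'-diyl hydrogen phosphate (5 mol %), 10 (3 equiv), 4 Å molecular sieves, toluene, −20 °C → rt
Reagents that add atoms: none
Why: The phosphoric acid protonates the benzylic hydroxyl of 7 and water is lost to give the (E)-ortho-quinone methide 11, which stays hydrogen-bonded through its carbonyl oxygen to the chiral phosphate; the electron-rich dioxole 10 then adds across O1–C8a–C4a–C4 in a concerted but asynchronous inverse-demand oxa-Diels–Alder reaction, the C3–C4 bond leading and the O1–C2 bond following. The closest known reaction type is the chiral Brønsted-acid-catalysed [4+2] cycloaddition of ortho-quinone methides, generated in situ from ortho-hydroxybenzhydrols, with enol ethers, enecarbamates and styrenes. Ring C is closed by the cycloaddition itself (six-membered [4+2] closure forming O1–C2 and C3–C4), and the dioxolane arrives cis-fused because the cis-alkene adds suprafacially. C4 is set by the face of 11 that the bound phosphate leaves open; C3 is set relative to C4 by endo approach of the two dioxole oxygens under the heterodiene combined with the E geometry of the methide, which places O3 cis to the ring D aryl; C2 follows from the cis geometry of the dienophile. The step needs endo selectivity and one enantioface: the E methide (ring D turned away from the carbonyl oxygen), the compact symmetric dienophile (no regiochemical question) and the tight ion pair in toluene should secure these, and the sieves keep the liberated water from hydrolysing 10.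

Step 7
Reactants: 12 cis-fused acetonide
Product: 13 (3S,4R)-7-(benzyloxy)-4-[2,4-bis(benzyloxy)-5-bromophenyl]-2-methoxychroman-3-ol (mixture of C2 epimers)
Conditions: camphorsulfonic acid (10 mol %), MeOH (10 equiv), CH2Cl2, 0 °C → rt; Et3N quench
Reagents that add atoms: methanol, CO
Why: acid-catalysed transacetalisation (Fischer-type glycosidation) opens the strained cis-fused ketal, acetone is lost and methanol caps C2; C3 and C4 are untouched, the limited amount of methanol keeps the cyclic acetal favoured over the open dimethyl acetal, and both C2 epimers converge in step 10.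

Step 8
Reactants: 13 2-methoxychroman-3-ol
Product: 14 (3S,4R)-3,7-bis(benzyloxy)-4-[2,4-bis(benzyloxy)-5-bromophenyl]-2-methoxychromane (mixture of C2 epimers)
Conditions: NaH, BnBr, Bu4NI (cat.), DMF, 0 °C → rt
Reagents that add atoms: benzyl bromide, BrCc1ccccc1
Why: Williamson benzylation of the secondary alcohol gives a non-participating O3 protecting group that survives the organolithium step and leaves in the final hydrogenolysis.

Step 9
Reactants: 15 [3,4-bis(benzyloxy)phenyl]boronic acid
Product: 16 potassium [3,4-bis(benzyloxy)phenyl]trifluoroborate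
Conditions: KHF2 (aq.), MeOH, rt; recrystallisation from acetone/Et2O
Reagents that add atoms: potassium hydrogen difluoride, [K+].F.[F-]
Why: standard conversion of a boronic acid into its air-stable trifluoroborate salt.

Step 10
Reactants: 14 2-methoxy-3-benzyloxychromane; 16 potassium aryltrifluoroborate
Product: 18 (2R,3S,4R)-3,7-bis(benzyloxy)-2-[3,4-bis(benzyloxy)phenyl]-4-[2,4-bis(benzyloxy)-5-bromophenyl]chromane (2,3-trans-3,4-cis), via oxocarbenium ion 17 (not isolated)
Conditions: BF3·OEt2 (3 equiv), 16 (2 equiv), MeCN/CH2Cl2, −30 → 0 °C; aq. NaHCO3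
Reagents that add atoms: none
Why: Lewis-acid-promoted addition of an organotrifluoroborate to a cyclic O,O-acetal: BF3 turns 16 into the aryldifluoroborane and ionises the methyl acetal to 17, and the aryl group is transferred ipso to C2 on the face opposite the cis-disposed 3-benzyloxy and C4-aryl groups (axial attack on the other face would be 1,3-diaxial to the ring D aryl), which sets C2 trans to O3 with the new aryl equatorial.

Step 11
Reactants: 19 (R)-4-benzyl-1,3-oxazolidin-2-one
Product: 21 (R)-4-benzyl-3-[(benzyloxy)acetyl]-1,3-oxazolidin-2-one, via N-lithio oxazolidinone 20 (not isolated)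
Conditions: n-BuLi, THF, −78 °C; then benzyloxyacetyl chloride, −78 → 0 °C
Reagents that add atoms: benzyloxyacetyl chloride, O=C(Cl)COCc1ccccc1
Why: N-acylation of the lithiated Evans auxiliary with an acid chloride.

Step 12
Reactants: 21 (R)-4-benzyl-3-[(benzyloxy)acetyl]-1,3-oxazolidin-2-one; 22 3,4-bis(benzyloxy)benzaldehyde
Product: 24 (R)-4-benzyl-3-[(2R,3S)-2-(benzyloxy)-3-[3,4-bis(benzyloxy)phenyl]-3-hydroxypropanoyl]-1,3-oxazolidin-2-one, via boron enolate 23 (not isolated)
Conditions: Bu2BOTf, Et3N, CH2Cl2, −78 → 0 °C; then 22, −78 → 0 °C; pH 7 buffer, MeOH, H2O2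
Reagents that add atoms: none
Why: Evans syn-glycolate aldol; the (Z)-boron enolate reacts through a closed chair transition state on the face away from the auxiliary benzyl group, so the (R)-auxiliary should set the syn (2R,3S) pair, which maps onto C3' and (before inversion) C2' of ring F.

Step 13
Reactants: 24 aldol adduct
Product: 25 (2R,3S)-2-(benzyloxy)-3-[3,4-bis(benzyloxy)phenyl]-3-hydroxy-N-methoxy-N-methylpropanamide
Conditions: MeNHOMe·HCl, AlMe3, CH2Cl2, −20 → 0 °C; Rochelle salt work-up
Reagents that add atoms: N,O-dimethylhydroxylamine hydrochloride, CNOC.Cl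
Why: aluminium-amide transamination of the imide, assisted by the free β-hydroxyl, releases the auxiliary and gives the Weinreb amide without touching either stereocentre.

Step 14
Reactants: 25 β-hydroxy Weinreb amide
Product: 26 (2R,3S)-2-(benzyloxy)-3-[3,4-bis(benzyloxy)phenyl]-3-[(tert-butyldimethylsilyl)oxy]-N-methoxy-N-methylpropanamide
Conditions: TBSOTf, 2,6-lutidine, CH2Cl2, −78 → 0 °C
Reagents that add atoms: tert-butyldimethylsilyl triflate, CC(C)(C)[Si](C)(C)OS(=O)(=O)C(F)(F)F
Why: silylation masks the benzylic hydroxyl with a group orthogonal to the α-benzyl ether, so that only this oxygen can later be activated.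

Step 15
Reactants: 18 ring D aryl bromide; 26 Weinreb amide
Product: 28 (2R,3S)-2-(benzyloxy)-3-[3,4-bis(benzyloxy)phenyl]-3-[(tert-butyldimethylsilyl)oxy]-1-{2,4-bis(benzyloxy)-5-[(2R,3S,4R)-3,7-bis(benzyloxy)-2-[3,4-bis(benzyloxy)phenyl]chroman-4-yl]phenyl}propan-1-one, via aryllithium 27 (not isolated)
Conditions: t-BuLi (2.0 equiv), THF, −78 °C; then 26 (1.3 equiv), −78 → −40 °C; aq. NH4Cl
Reagents that add atoms: none
Why: bromine–lithium exchange is faster than any deprotonation at −78 °C, and the Weinreb ketone synthesis stops at the chelated tetrahedral intermediate, which prevents over-addition and epimerisation of the α-alkoxy centre; this forms the C4a'–C4' bond.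

Step 16
Reactants: 28 aryl ketone
Product: 29 (2R,3S)-2-(benzyloxy)-3-[3,4-bis(benzyloxy)phenyl]-3-[(tert-butyldimethylsilyl)oxy]-1-{4-(benzyloxy)-2-hydroxy-5-[(2R,3S,4R)-3,7-bis(benzyloxy)-2-[3,4-bis(benzyloxy)phenyl]chroman-4-yl]phenyl}propan-1-one
Conditions: MgBr2·OEt2 (3 equiv), toluene/Et2O, rt → 40 °C; then 0.5 M HCl
Reagents that add atoms: none
Why: chelation-controlled debenzylation; magnesium bridges the ketone oxygen and the ortho aryl ether oxygen, and bromide removes only that benzyl group as a chelated magnesium phenoxide, freeing the future O1'.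

Step 17
Reactants: 29 ortho-hydroxyaryl ketone silyl ether
Product: 30 (2R,3S)-2-(benzyloxy)-3-[3,4-bis(benzyloxy)phenyl]-3-hydroxy-1-{4-(benzyloxy)-2-hydroxy-5-[(2R,3S,4R)-3,7-bis(benzyloxy)-2-[3,4-bis(benzyloxy)phenyl]chroman-4-yl]phenyl}propan-1-one
Conditions: HF·pyridine, pyridine, THF, 0 °C → rt
Reagents that add atoms: none
Why: buffered fluoride desilylation frees the benzylic alcohol under non-basic conditions, avoiding retro-aldol cleavage or β-elimination of the β-hydroxy ketone.

Step 18
Reactants: 30 hydroxy ketone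
Product: 31 (2R,3R)-3,7-bis(benzyloxy)-2-[3,4-bis(benzyloxy)phenyl]-6-[(2R,3S,4R)-3,7-bis(benzyloxy)-2-[3,4-bis(benzyloxy)phenyl]chroman-4-yl]chroman-4-one
Conditions: PPh3, diisopropyl azodicarboxylate, THF, 0 °C → rt
Reagents that add atoms: none
Why: intramolecular Mitsunobu etherification; the chelated phenol displaces the activated benzylic hydroxyl with inversion (S → R at C2'), closing ring F as the 2,3-trans dihydroflavonol while C3' is untouched.

Step 19
Reactants: 31 octabenzyl ether
Product: 32 (2R,3R)-2-(3,4-dihydroxyphenyl)-6-[(2R,3S,4S)-2-(3,4-dihydroxyphenyl)-3,7-dihydroxychroman-4-yl]-3,7-dihydroxychroman-4-one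
Conditions: H2 (1 atm), Pd(OH)2/C, THF/MeOH, rt
Reagents that add atoms: none
Why: hydrogenolysis of the eight benzyl ethers under neutral conditions, which are expected to leave the electron-rich chromanone carbonyl and the cyclic benzylic C–O bonds intact; the ketone is reduced only afterwards because a benzylic C4' alcohol would not survive hydrogenolysis.

Step 20
Reactants: 32 free phenolic ketone
Product: 33 (2R,3S,4R)-2-(3,4-dihydroxyphenyl)-6-[(2R,3S,4S)-2-(3,4-dihydroxyphenyl)-3,7-dihydroxychroman-4-yl]chromane-3,4,7-triol (CNP0280090.2)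
Conditions: NaBH4 (excess), EtOH, 0 °C → rt; acetone quench, work-up at pH 6–7, Sephadex LH-20
Reagents that add atoms: none
Why: borohydride reduction of a 2,3-trans dihydroflavonol, the known way from fustin-type ketones to 2,3-trans-3,4-trans flavan-3,4-diols; hydride adds axially, cis to the 3'-OH, so the new 4'-OH is equatorial and trans to the 3'-OH (4'R), and the near-neutral work-up protects the acid-labile benzylic diol.

**Compound list**

1 | 2,4-dihydroxybenzaldehyde | O=Cc1ccc(O)cc1O | starting material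
2 | 4-(benzyloxy)-2-hydroxybenzaldehyde | O=Cc1ccc(OCc2ccccc2)cc1O | intermediate
3 | 4,6-dibromoresorcinol | Oc1cc(O)c(Br)cc1Br | starting material
4 | 1,5-bis(benzyloxy)-2,4-dibromobenzene | Brc1cc(Br)c(OCc2ccccc2)cc1OCc1ccccc1 | intermediate
5 | [2,4-bis(benzyloxy)-5-bromophenyl]lithium | [Li]c1cc(Br)c(OCc2ccccc2)cc1OCc1ccccc1 | intermediate (not isolated)
6 | sodium 5-(benzyloxy)-2-formylphenolate | [Na+].[O-]c1cc(OCc2ccccc2)ccc1C=O | intermediate (not isolated)
7 | [4-(benzyloxy)-2-hydroxyphenyl][2,4-bis(benzyloxy)-5-bromophenyl]methanol, racemic | OC(c1ccc(OCc2ccccc2)cc1O)c1cc(Br)c(OCc2ccccc2)cc1OCc1ccccc1 | intermediate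
8 | 2,2-dimethyl-1,3-dioxolane | CC1(C)OCCO1 | starting material
9 | 4-chloro-2,2-dimethyl-1,3-dioxolane, racemic | CC1(C)OCC(Cl)O1 | intermediate
10 | 2,2-dimethyl-1,3-dioxole | CC1(C)OC=CO1 | intermediate
11 | (E)-3-(benzyloxy)-6-[2,4-bis(benzyloxy)-5-bromobenzylidene]cyclohexa-2,4-dien-1-one (ortho-quinone methide) | O=C1C=C(OCc2ccccc2)C=C/C1=C\c1cc(Br)c(OCc2ccccc2)cc1OCc1ccccc1 | intermediate (not isolated)
12 | (2S,3S,4R)-7-(benzyloxy)-4-[2,4-bis(benzyloxy)-5-bromophenyl]chromane-2,3-diol 2,3-O-isopropylidene acetal, all-cis | c1ccccc1COc1ccc2c(c1)O[C@H]1OC(C)(C)O[C@H]1[C@H]2c1cc(Br)c(OCc2ccccc2)cc1OCc1ccccc1 | intermediate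
13 | (3S,4R)-7-(benzyloxy)-4-[2,4-bis(benzyloxy)-5-bromophenyl]-2-methoxychroman-3-ol, C2 epimers | c1ccccc1COc1ccc2c(c1)OC(OC)[C@@H](O)[C@H]2c1cc(Br)c(OCc2ccccc2)cc1OCc1ccccc1 | intermediate
14 | (3S,4R)-3,7-bis(benzyloxy)-4-[2,4-bis(benzyloxy)-5-bromophenyl]-2-methoxychromane, C2 epimers | c1ccccc1COc1ccc2c(c1)OC(OC)[C@@H](OCc1ccccc1)[C@H]2c1cc(Br)c(OCc2ccccc2)cc1OCc1ccccc1 | intermediate
15 | [3,4-bis(benzyloxy)phenyl]boronic acid | OB(O)c1ccc(OCc2ccccc2)c(OCc2ccccc2)c1 | starting material
16 | potassium [3,4-bis(benzyloxy)phenyl]trifluoroborate | [K+].F[B-](F)(F)c1ccc(OCc2ccccc2)c(OCc2ccccc2)c1 | intermediate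
17 | (3S,4S)-3,7-bis(benzyloxy)-4-[2,4-bis(benzyloxy)-5-bromophenyl]-3,4-dihydrochromen-1-ium (C2 oxocarbenium ion) | c1ccccc1COc1ccc2c(c1)[O+]=C[C@@H](OCc1ccccc1)[C@H]2c1cc(Br)c(OCc2ccccc2)cc1OCc1ccccc1 | intermediate (not isolated)
18 | (2R,3S,4R)-3,7-bis(benzyloxy)-2-[3,4-bis(benzyloxy)phenyl]-4-[2,4-bis(benzyloxy)-5-bromophenyl]chromane | c1ccccc1COc1ccc2c(c1)O[C@H](c1ccc(OCc3ccccc3)c(OCc3ccccc3)c1)[C@@H](OCc1ccccc1)[C@H]2c1cc(Br)c(OCc2ccccc2)cc1OCc1ccccc1 | intermediate
19 | (R)-4-benzyl-1,3-oxazolidin-2-one | O=C1N[C@H](Cc2ccccc2)CO1 | starting material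
20 | lithium salt of (R)-4-benzyl-1,3-oxazolidin-2-one | [Li]N1[C@H](Cc2ccccc2)COC1=O | intermediate (not isolated)
21 | (R)-4-benzyl-3-[(benzyloxy)acetyl]-1,3-oxazolidin-2-one | O=C(COCc1ccccc1)N1[C@H](Cc2ccccc2)COC1=O | intermediate
22 | 3,4-bis(benzyloxy)benzaldehyde | O=Cc1ccc(OCc2ccccc2)c(OCc2ccccc2)c1 | starting material
23 | (Z)-dibutylboron enolate of 21 | CCCCB(CCCC)O/C(=C\OCc1ccccc1)N1[C@H](Cc2ccccc2)COC1=O | intermediate (not isolated)
24 | (R)-4-benzyl-3-[(2R,3S)-2-(benzyloxy)-3-[3,4-bis(benzyloxy)phenyl]-3-hydroxypropanoyl]-1,3-oxazolidin-2-one | O=C([C@H](OCc1ccccc1)[C@@H](O)c1ccc(OCc2ccccc2)c(OCc2ccccc2)c1)N1[C@H](Cc2ccccc2)COC1=O | intermediate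
25 | (2R,3S)-2-(benzyloxy)-3-[3,4-bis(benzyloxy)phenyl]-3-hydroxy-N-methoxy-N-methylpropanamide | CON(C)C(=O)[C@H](OCc1ccccc1)[C@@H](O)c1ccc(OCc2ccccc2)c(OCc2ccccc2)c1 | intermediate
26 | (2R,3S)-2-(benzyloxy)-3-[3,4-bis(benzyloxy)phenyl]-3-[(tert-butyldimethylsilyl)oxy]-N-methoxy-N-methylpropanamide | CON(C)C(=O)[C@H](OCc1ccccc1)[C@@H](O[Si](C)(C)C(C)(C)C)c1ccc(OCc2ccccc2)c(OCc2ccccc2)c1 | intermediate
27 | aryllithium from 18 (lithium in place of bromine on ring D) | c1ccccc1COc1ccc2c(c1)O[C@H](c1ccc(OCc3ccccc3)c(OCc3ccccc3)c1)[C@@H](OCc1ccccc1)[C@H]2c1cc([Li])c(OCc2ccccc2)cc1OCc1ccccc1 | intermediate (not isolated)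
28 | (2R,3S)-2-(benzyloxy)-3-[3,4-bis(benzyloxy)phenyl]-3-[(tert-butyldimethylsilyl)oxy]-1-{2,4-bis(benzyloxy)-5-[(2R,3S,4R)-3,7-bis(benzyloxy)-2-[3,4-bis(benzyloxy)phenyl]chroman-4-yl]phenyl}propan-1-one | c1ccccc1COc1ccc2c(c1)O[C@H](c1ccc(OCc3ccccc3)c(OCc3ccccc3)c1)[C@@H](OCc1ccccc1)[C@H]2c1cc(C(=O)[C@H](OCc2ccccc2)[C@@H](O[Si](C)(C)C(C)(C)C)c2ccc(OCc3ccccc3)c(OCc3ccccc3)c2)c(OCc2ccccc2)cc1OCc1ccccc1 | intermediate
29 | as 28 with the benzyloxy group ortho to the ketone replaced by hydroxyl | c1ccccc1COc1ccc2c(c1)O[C@H](c1ccc(OCc3ccccc3)c(OCc3ccccc3)c1)[C@@H](OCc1ccccc1)[C@H]2c1cc(C(=O)[C@H](OCc2ccccc2)[C@@H](O[Si](C)(C)C(C)(C)C)c2ccc(OCc3ccccc3)c(OCc3ccccc3)c2)c(O)cc1OCc1ccccc1 | intermediate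
30 | as 29 with the silyl ether replaced by a free (3S) hydroxyl | c1ccccc1COc1ccc2c(c1)O[C@H](c1ccc(OCc3ccccc3)c(OCc3ccccc3)c1)[C@@H](OCc1ccccc1)[C@H]2c1cc(C(=O)[C@H](OCc2ccccc2)[C@@H](O)c2ccc(OCc3ccccc3)c(OCc3ccccc3)c2)c(O)cc1OCc1ccccc1 | intermediate
31 | (2R,3R)-3,7-bis(benzyloxy)-2-[3,4-bis(benzyloxy)phenyl]-6-[(2R,3S,4R)-3,7-bis(benzyloxy)-2-[3,4-bis(benzyloxy)phenyl]chroman-4-yl]chroman-4-one | c1ccccc1COc1ccc2c(c1)O[C@H](c1ccc(OCc3ccccc3)c(OCc3ccccc3)c1)[C@@H](OCc1ccccc1)[C@H]2c1cc2c(cc1OCc1ccccc1)O[C@H](c1ccc(OCc3ccccc3)c(OCc3ccccc3)c1)[C@@H](OCc1ccccc1)C2=O | intermediate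
32 | (2R,3R)-2-(3,4-dihydroxyphenyl)-6-[(2R,3S,4S)-2-(3,4-dihydroxyphenyl)-3,7-dihydroxychroman-4-yl]-3,7-dihydroxychroman-4-one | Oc1ccc2c(c1)O[C@H](c1ccc(O)c(O)c1)[C@@H](O)[C@H]2c1cc2c(cc1O)O[C@H](c1ccc(O)c(O)c1)[C@@H](O)C2=O | intermediate
33 | (2R,3S,4R)-2-(3,4-dihydroxyphenyl)-6-[(2R,3S,4S)-2-(3,4-dihydroxyphenyl)-3,7-dihydroxychroman-4-yl]chromane-3,4,7-triol | Oc1ccc2c(c1)O[C@H](c1ccc(O)c(O)c1)[C@@H](O)[C@H]2c1cc2c(cc1O)O[C@H](c1ccc(O)c(O)c1)[C@@H](O)[C@@H]2O | target

**Step count**

Total: 20 steps. Longest linear sequence: 12 steps (1 → 3 → 6 → 7 → 8 → 10 → 15 → 16 → 17 → 18 → 19 → 20).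

**Steps most likely to fail**

Step 6 (key step). The phosphate may discriminate poorly between the two faces of 11, since the dioxole has no hydrogen-bond donor to tie it to the catalyst. Endo selectivity may also erode, and the liberated water may hydrolyse 10. The fallback replaces catalyst control by resolution. It sets out from 7 and 10, which are combined with achiral diphenyl phosphate (5 mol %) and 4 Å sieves in toluene to give the racemic endo adduct, that is 12 together with the enantiomeric adduct F1. The two are separated by preparative supercritical-fluid chromatography on an amylose tris(3,5-dimethylphenylcarbamate) phase, and the route is rejoined at 12.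

Step 10. The aryl group may be delivered to the wrong face of 17, giving the 2,3-cis epimer, or 17 may lose H-3 to give the 4H-chromene enol ether. The fallback replaces steric control by anchimeric control. It sets out from 13, whose 3-OH is benzoylated (BzCl, pyridine, CH2Cl2) to the 3-O-benzoate F2. BF3·OEt2 and 16 then ionise C2 with participation of the benzoate; the cis-fused dioxolenium ion blocks the top face, suppresses elimination and enforces attack trans to O3, giving the 2,3-trans 2-aryl benzoate F3. Methanolysis (NaOMe, MeOH/THF) frees the flavan-3-ol F4, and NaH/BnBr returns the route at 18.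

Step 16. Debenzylation may be unselective, because the α-benzyloxy ketone offers a second chelate, or cleavage at the hindered ketone may be incomplete. The fallback deprotects globally first and then closes the ring under acid. It sets out from 28, where hydrogenolysis (H2, Pd(OH)2/C, EtOAc/THF) removes all nine benzyl groups to give the polyphenolic silyl ether F5. Aqueous HF in MeCN then removes the silyl group and ionises the 3,4-dihydroxybenzylic position to a para-quinone-methide-type cation. The single phenol ortho to the ketone captures it to give the thermodynamically preferred 2,3-trans ring F, with C3' retained. This joins the route at 32 and bypasses steps 16 to 19.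

**Further compounds**

F1 | step 6 | (2R,3R,4S)-enantiomer of acetonide 12 | c1ccccc1COc1ccc2c(c1)O[C@@H]1OC(C)(C)O[C@@H]1[C@@H]2c1cc(Br)c(OCc2ccccc2)cc1OCc1ccccc1
F2 | step 10 | (3S,4R)-7-(benzyloxy)-4-[2,4-bis(benzyloxy)-5-bromophenyl]-2-methoxychroman-3-yl benzoate, C2 epimers | c1ccccc1COc1ccc2c(c1)OC(OC)[C@@H](OC(=O)c1ccccc1)[C@H]2c1cc(Br)c(OCc2ccccc2)cc1OCc1ccccc1
F3 | step 10 | (2R,3S,4R)-7-(benzyloxy)-2-[3,4-bis(benzyloxy)phenyl]-4-[2,4-bis(benzyloxy)-5-bromophenyl]chroman-3-yl benzoate | c1ccccc1COc1ccc2c(c1)O[C@H](c1ccc(OCc3ccccc3)c(OCc3ccccc3)c1)[C@@H](OC(=O)c1ccccc1)[C@H]2c1cc(Br)c(OCc2ccccc2)cc1OCc1ccccc1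
F4 | step 10 | (2R,3S,4R)-7-(benzyloxy)-2-[3,4-bis(benzyloxy)phenyl]-4-[2,4-bis(benzyloxy)-5-bromophenyl]chroman-3-ol | c1ccccc1COc1ccc2c(c1)O[C@H](c1ccc(OCc3ccccc3)c(OCc3ccccc3)c1)[C@@H](O)[C@H]2c1cc(Br)c(OCc2ccccc2)cc1OCc1ccccc1
F5 | step 16 | (2R,3S)-3-[(tert-butyldimethylsilyl)oxy]-3-(3,4-dihydroxyphenyl)-1-{5-[(2R,3S,4S)-2-(3,4-dihydroxyphenyl)-3,7-dihydroxychroman-4-yl]-2,4-dihydroxyphenyl}-2-hydroxypropan-1-one | Oc1ccc2c(c1)O[C@H](c1ccc(O)c(O)c1)[C@@H](O)[C@H]2c1cc(C(=O)[C@H](O)[C@@H](O[Si](C)(C)C(C)(C)C)c2ccc(O)c(O)c2)c(O)cc1O
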